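**Retrosynthetic overview**

1. Labels: ring A is the cyclohexenone (C1′ carries the linker, C2′ the vinylic methyl, C3′ the carbonyl, C4′ and C5′ the two CH2, C6′ the gem-dimethyl carbon); ring B is the 1,2-dioxane (O1, O2, C3 with the propanoate, C4, C5, quaternary C6); the linker is Cα (on C6) and Cβ (on C1′).
2. Last C–C bond: Cα=Cβ by Horner–Wadsworth–Emmons union of a ring B peroxy aldehyde with a ring A phosphonate, then diimide saturation of that alkene only.
3. Ring A is closed at C4′–C5′ by an iridium-catalysed hydrogen-borrowing cyclisation of a δ-hydroxy enone stored as a lactol. The enabling feature: the C3′ carbonyl makes C4′ an enolisable α′-carbon, the quaternary C6′ makes C5′ a neopentyl carbinol whose aldehyde cannot enolise, and the tetrasubstituted C1′=C2′ bond (fixed Z by a temporary dihydropyranone ring) holds both termini cis.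
4. Ring B: O2–C3 by invertive 6-exo-tet alkylation of a tertiary hydroperoxide; C6–O1 by invertive perhydrolysis of a 2,2-disubstituted epoxide derived from (S)-2-methylglycidol; C2 and C3 by anti-selective crotylboration.
5. Order of rings: temporary dihydropyranone (step 2), ring A (step 4), ring B (step 13); the two rings are joined in step 17.

Key step: step 4

Remark: 1 is taken as a purchasable chemical (otherwise one step from 3-methylbutan-2-one and formaldehyde); several R/S descriptors change along the route only because CIP priorities change, not because a centre is touched.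

**Ring A branch**

Step 1
Reactants: 1 4-hydroxy-3,3-dimethylbutan-2-one; 2 2-(diethoxyphosphoryl)propanoic acid
Product: 3 2,2-dimethyl-3-oxobutyl 2-(diethoxyphosphoryl)propanoate
Conditions: DCC, DMAP (cat.), CH2Cl2, 0 °C to rt
Reagents that add atoms: none
Why: Steglich esterification of an unhindered primary alcohol tethers the phosphonate to the ketone; the phosphonate α-carbon is racemic and becomes sp2 in step 2.

Step 2
Reactants: 3 2,2-dimethyl-3-oxobutyl 2-(diethoxyphosphoryl)propanoate
Product: 4 3,4,5,5-tetramethyl-5,6-dihydro-2H-pyran-2-one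
Conditions: NaH, THF, 0 °C to 60 °C
Reagents that add atoms: none
Why: Intramolecular Horner–Wadsworth–Emmons olefination of the ketone; closing a six-membered lactone allows only the Z-tetrasubstituted alkene, so the future C3′ and C6′ end up cis without any stereocentre being formed.

Step 3
Reactants: 4 3,4,5,5-tetramethyl-5,6-dihydro-2H-pyran-2-one
Product: 5 2,3,4,5,5-pentamethyl-5,6-dihydro-2H-pyran-2-ol
Conditions: MeLi (1.05 equiv), Et2O/THF, −78 °C; then H2O
Reagents that add atoms: methyllithium, [Li]C
Why: 1,2-Addition of an organolithium to a lactone stops at the lithium hemiketal at low temperature (conjugate addition is blocked by the fully substituted β-carbon), which installs C4′ as a methyl ketone masked in a lactol whose anomeric configuration is irrelevant.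

Step 4
Reactants: 5 2,3,4,5,5-pentamethyl-5,6-dihydro-2H-pyran-2-ol
Product: 9 2,3,4,4-tetramethylcyclohex-2-en-1-one, via hydroxy enone 6 (not isolated), via keto aldehyde 7 (not isolated), via dienone 8 (not isolated)
Conditions: [Cp*IrCl2]2 (2 mol%), KOH (20 mol%), toluene, 100 °C, sealed tube, Ar
Reagents that add atoms: none
Why: KOH opens lactol 5 to the Z-hydroxy enone 6, whose neopentyl alkoxide is dehydrogenated on Cp*Ir (β-hydride elimination) to the non-enolisable aldehyde 7 with the hydrogen stored as an iridium hydride; the α′-enolate at C4′ adds to the C5′ aldehyde, E1cB loss of water gives the cross-conjugated dienone 8, and the iridium hydride returns the hydrogen by 1,4-addition at C5′ to leave C4′–C5′ as a single bond in 9. The closest known reaction type is the iridium-catalysed hydrogen-borrowing α-alkylation of methyl ketones with primary alcohols, run here intramolecularly. Ring A closes in a 6-(enolexo)-exo-trig aldol mode, helped by the gem-dimethyl group at C6′ and by the cis arrangement of both arms on the C1′=C2′ bond. No stereocentre is formed. The step needs site selectivity among the enolisable positions and chemoselectivity in the hydride return: only the C4′ enolate reaches the aldehyde through a six-membered transition state (attack from Cβ or C2′ of the extended enolate would give a four-membered ring), and only the disubstituted C4′=C5′ bond of 8 is open to hydride, the tetrasubstituted C1′=C2′ bond is not. Any E isomer formed by dienolate equilibration under the basic conditions is not lost, because it returns to the Z isomer that alone can cyclise.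

Step 5
Reactants: 9 2,3,4,4-tetramethylcyclohex-2-en-1-one
Product: 10 3-(bromomethyl)-2,4,4-trimethylcyclohex-2-en-1-one
Conditions: NBS, AIBN (cat.), PhCF3, 80 °C
Reagents that add atoms: N-bromosuccinimide, BrN1C(=O)CCC1=O
Why: Wohl–Ziegler bromination; hydrogen abstraction from the Cβ methyl gives the radical that is delocalised over C2′ and the carbonyl oxygen, and the ring γ-position C6′ is quaternary and cannot compete.

Step 6
Reactants: 10 3-(bromomethyl)-2,4,4-trimethylcyclohex-2-en-1-one
Product: 11 diethyl [(2,6,6-trimethyl-3-oxocyclohex-1-en-1-yl)methyl]phosphonate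
Conditions: P(OEt)3, toluene, 110 °C
Reagents that add atoms: triethyl phosphite, CCOP(OCC)OCC
Why: Michaelis–Arbuzov reaction of a primary allylic bromide.

**Ring B branch**

Step 7
Reactants: 12 [(2S)-2-methyloxiran-2-yl]methanol
Product: 13 (2R)-2-methylhex-5-ene-1,2-diol
Conditions: CH2=CHCH2MgCl (2.5 equiv), CuI (10 mol%), THF, −30 to 0 °C; then H2O
Reagents that add atoms: allylmagnesium chloride, C=CC[Mg]Cl
Why: Copper-catalysed SN2 opening of the epoxide by the Grignard reagent at its unsubstituted carbon; the quaternary stereocentre (future C6) is not touched.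

Step 8
Reactants: 13 (2R)-2-methylhex-5-ene-1,2-diol
Product: 15 (2R)-2-(but-3-en-1-yl)-2-methyloxirane, via primary tosylate 14 (not isolated)
Conditions: TsCl, Et3N, Bu2SnO (2 mol%), CH2Cl2, 0 °C; then K2CO3, MeOH, rt
Reagents that add atoms: none
Why: Tin-catalysed sulfonylation of the primary hydroxyl followed by Williamson-type 3-exo-tet closure from the tertiary alkoxide; the C–O bond at the stereocentre is retained.

Step 9
Reactants: 15 (2R)-2-(but-3-en-1-yl)-2-methyloxirane
Product: 17 3-[(2R)-2-methyloxiran-2-yl]propanal, via ozonide 16 (not isolated)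
Conditions: O3, CH2Cl2, −78 °C; then Me2S, −78 °C to rt
Reagents that add atoms: ozone, [O-][O+]=O
Why: Ozonolysis with reductive work-up; the epoxide is inert to ozone and to Me2S.

Step 10
Reactants: 17 3-[(2R)-2-methyloxiran-2-yl]propanal
Product: 19 (3S,4R)-3-methyl-6-[(2R)-2-methyloxiran-2-yl]hex-1-en-4-ol, via borate ester 18 (not isolated)
Conditions: diisopropyl (R,R)-tartrate (E)-crotylboronate (1.5 equiv), 4 Å molecular sieves, toluene, −78 °C; then 1 M NaOH
Reagents that add atoms: diisopropyl (4R,5R)-2-[(E)-but-2-en-1-yl]-1,3,2-dioxaborolane-4,5-dicarboxylate, C/C=C/CB1O[C@@H](C(=O)OC(C)C)[C@H](C(=O)OC(C)C)O1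
Why: Tartrate-controlled crotylboration through a closed chair transition state, in which the E geometry gives the anti relationship and the (R,R)-tartrate is expected to direct attack to the si face of the aldehyde (4R), sets the future C2 and the pre-inversion C3; no Lewis acid is present, so the epoxide should survive, and any minor diastereomer from imperfect facial control is removed here or at 22.

Step 11
Reactants: 19 (3S,4R)-3-methyl-6-[(2R)-2-methyloxiran-2-yl]hex-1-en-4-ol
Product: 20 (3S,4R)-3-methyl-6-[(2R)-2-methyloxiran-2-yl]hex-1-en-4-yl methanesulfonate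
Conditions: MsCl, Et3N, CH2Cl2, −10 °C
Reagents that add atoms: methanesulfonyl chloride, CS(=O)(=O)Cl
Why: O-Sulfonylation with retention at the carbinol carbon; the basic medium avoids acid-triggered opening of the epoxide by the neighbouring hydroxyl.

Step 12
Reactants: 20 (3S,4R)-3-methyl-6-[(2R)-2-methyloxiran-2-yl]hex-1-en-4-yl methanesulfonate
Product: 21 (3S,4R,7S)-7-hydroperoxy-8-hydroxy-3,7-dimethyloct-1-en-4-yl methanesulfonate
Conditions: H2O2 (anhydrous solution in Et2O, 10 equiv), H3PMo12O40 (5 mol%), Et2O, rt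
Reagents that add atoms: hydrogen peroxide, OO
Why: Acid-catalysed perhydrolysis of a 2,2-disubstituted epoxide, in which hydrogen peroxide enters at the more substituted carbon anti to the departing oxygen (borderline SN2), should set C6 with inversion, the (R)-epoxide giving the (7S)-hydroperoxide; the mesylate and the vinyl group are inert.

Step 13
Reactants: 21 (3S,4R,7S)-7-hydroperoxy-8-hydroxy-3,7-dimethyloct-1-en-4-yl methanesulfonate
Product: 22 [(3S,6S)-6-[(2S)-but-3-en-2-yl]-3-methyl-1,2-dioxan-3-yl]methanol
Conditions: KOtBu (1.0 equiv), 18-crown-6, toluene, 0 °C to rt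
Reagents that add atoms: none
Why: 6-exo-tet intramolecular SN2 alkylation of the hydroperoxide anion (the only group deprotonated by one equivalent of base, and an α-effect nucleophile) at the secondary mesylate closes ring B and inverts that carbon to the C3 configuration of the target.

Step 14
Reactants: 22 [(3S,6S)-6-[(2S)-but-3-en-2-yl]-3-methyl-1,2-dioxan-3-yl]methanol
Product: 25 (2R)-2-[(3S,6S)-6-(hydroxymethyl)-6-methyl-1,2-dioxan-3-yl]propanoic acid, via ozonide 23 (not isolated), via aldehyde 24 (not isolated)
Conditions: O3, CH2Cl2, −78 °C; Me2S; evaporation; then NaClO2, NaH2PO4, 2-methylbut-2-ene, t-BuOH/H2O, 0 °C to rt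
Reagents that add atoms: ozone, [O-][O+]=O; sodium chlorite, [Na+].[O-]Cl=O
Why: Ozonolysis followed by Pinnick oxidation, both of which spare dialkyl peroxides; the buffered chlorite step should neither epimerise the α-stereocentre nor touch the primary alcohol.

Step 15
Reactants: 25 (2R)-2-[(3S,6S)-6-(hydroxymethyl)-6-methyl-1,2-dioxan-3-yl]propanoic acid
Product: 26 methyl (2R)-2-[(3S,6S)-6-(hydroxymethyl)-6-methyl-1,2-dioxan-3-yl]propanoate
Conditions: Me3SiCHN2, toluene/MeOH, 0 °C
Reagents that add atoms: (trimethylsilyl)diazomethane, C[Si](C)(C)C=[N+]=[N-]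
Why: Diazoalkane esterification under neutral conditions leaves the peroxide and the α-stereocentre untouched.

Step 16
Reactants: 26 methyl (2R)-2-[(3S,6S)-6-(hydroxymethyl)-6-methyl-1,2-dioxan-3-yl]propanoate
Product: 27 methyl (2R)-2-[(3S,6S)-6-formyl-6-methyl-1,2-dioxan-3-yl]propanoate
Conditions: DMP, CH2Cl2, 0 °C to rt
Reagents that add atoms: none
Why: Hypervalent-iodine oxidation of the primary alcohol under neutral conditions; the aldehyde has no α-hydrogen, so it can neither enolise nor eliminate the peroxide.

**Union**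

Step 17
Reactants: 11 diethyl [(2,6,6-trimethyl-3-oxocyclohex-1-en-1-yl)methyl]phosphonate; 27 methyl (2R)-2-[(3S,6S)-6-formyl-6-methyl-1,2-dioxan-3-yl]propanoate
Product: 28 methyl (2R)-2-[(3S,6S)-6-methyl-6-[(E)-2-(2,6,6-trimethyl-3-oxocyclohex-1-en-1-yl)ethenyl]-1,2-dioxan-3-yl]propanoate
Conditions: 11, NaH (0.95 equiv), THF, 0 °C; then 27, −78 to 0 °C
Reagents that add atoms: none
Why: Horner–Wadsworth–Emmons olefination with the preformed anion of the vinylogous β-keto phosphonate (Cβ is the only position both α to phosphorus and vinylogous to the ketone); the anion is too weakly basic to enolise the β-peroxy ester, and the alkene geometry is immaterial.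

Step 18
Reactants: 28 methyl (2R)-2-[(3S,6S)-6-methyl-6-[(E)-2-(2,6,6-trimethyl-3-oxocyclohex-1-en-1-yl)ethenyl]-1,2-dioxan-3-yl]propanoate
Product: 29 methyl (2R)-2-[(3S,6R)-6-methyl-6-[2-(2,6,6-trimethyl-3-oxocyclohex-1-en-1-yl)ethyl]-1,2-dioxan-3-yl]propanoate (methyl diacarnoate A)
Conditions: KO2CN=NCO2K (excess, in portions), AcOH, MeOH/CH2Cl2, 0 °C to rt
Reagents that add atoms: none
Why: Diimide reduction (concerted syn transfer of two hydrogens) should saturate only the disubstituted Cα=Cβ bond, leaving the O–O bond, both carbonyls and the tetrasubstituted C1′=C2′ bond intact; no stereocentre is affected.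

**Compound list**

1 | 4-hydroxy-3,3-dimethylbutan-2-one | CC(=O)C(C)(C)CO | starting material
2 | 2-(diethoxyphosphoryl)propanoic acid | CCOP(=O)(OCC)C(C)C(=O)O | starting material
3 | 2,2-dimethyl-3-oxobutyl 2-(diethoxyphosphoryl)propanoate | CCOP(=O)(OCC)C(C)C(=O)OCC(C)(C)C(C)=O | intermediate
4 | 3,4,5,5-tetramethyl-5,6-dihydro-2H-pyran-2-one | CC1=C(C)C(C)(C)COC1=O | intermediate
5 | 2,3,4,5,5-pentamethyl-5,6-dihydro-2H-pyran-2-ol (lactol, either anomer) | CC1=C(C)C(C)(C)COC1(C)O | intermediate
6 | (Z)-6-hydroxy-3,4,5,5-tetramethylhex-3-en-2-one | C/C(C(C)=O)=C(\C)C(C)(C)CO | intermediate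
7 | (Z)-2,2,3,4-tetramethyl-5-oxohex-3-enal | C/C(C(C)=O)=C(\C)C(C)(C)C=O | intermediate
8 | 2,3,4,4-tetramethylcyclohexa-2,5-dien-1-one | CC1=C(C)C(C)(C)C=CC1=O | intermediate
9 | 2,3,4,4-tetramethylcyclohex-2-en-1-one | CC1=C(C)C(C)(C)CCC1=O | intermediate
10 | 3-(bromomethyl)-2,4,4-trimethylcyclohex-2-en-1-one | CC1=C(CBr)C(C)(C)CCC1=O | intermediate
11 | diethyl [(2,6,6-trimethyl-3-oxocyclohex-1-en-1-yl)methyl]phosphonate | CCOP(=O)(OCC)CC1=C(C)C(=O)CCC1(C)C | intermediate
12 | [(2S)-2-methyloxiran-2-yl]methanol ((S)-2-methylglycidol) | C[C@]1(CO)CO1 | starting material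
13 | (2R)-2-methylhex-5-ene-1,2-diol | C=CCC[C@](C)(CO)O | intermediate
14 | (2R)-2-hydroxy-2-methylhex-5-en-1-yl 4-methylbenzenesulfonate | C=CCC[C@](C)(COS(=O)(=O)c1ccc(C)cc1)O | intermediate
15 | (2R)-2-(but-3-en-1-yl)-2-methyloxirane | C=CCC[C@]1(C)CO1 | intermediate
16 | ozonide of 15: (2R)-2-methyl-2-[2-(1,2,4-trioxolan-3-yl)ethyl]oxirane | C1(CC[C@]2(C)CO2)OOCO1 | intermediate
17 | 3-[(2R)-2-methyloxiran-2-yl]propanal | O=CCC[C@]1(C)CO1 | intermediate
18 | diisopropyl (4R,5R)-2-{[(3S,4R)-3-methyl-6-[(2R)-2-methyloxiran-2-yl]hex-1-en-4-yl]oxy}-1,3,2-dioxaborolane-4,5-dicarboxylate | C=C[C@H](C)[C@H](OB2O[C@@H](C(=O)OC(C)C)[C@H](C(=O)OC(C)C)O2)CC[C@]1(C)CO1 | intermediate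
19 | (3S,4R)-3-methyl-6-[(2R)-2-methyloxiran-2-yl]hex-1-en-4-ol | C=C[C@H](C)[C@H](O)CC[C@]1(C)CO1 | intermediate
20 | (3S,4R)-3-methyl-6-[(2R)-2-methyloxiran-2-yl]hex-1-en-4-yl methanesulfonate | C=C[C@H](C)[C@H](OS(C)(=O)=O)CC[C@]1(C)CO1 | intermediate
21 | (3S,4R,7S)-7-hydroperoxy-8-hydroxy-3,7-dimethyloct-1-en-4-yl methanesulfonate | C=C[C@H](C)[C@H](OS(C)(=O)=O)CC[C@@](C)(CO)OO | intermediate
22 | [(3S,6S)-6-[(2S)-but-3-en-2-yl]-3-methyl-1,2-dioxan-3-yl]methanol | C=C[C@H](C)[C@@H]1CC[C@@](C)(CO)OO1 | intermediate
23 | ozonide of 22 (1,2,4-trioxolan-3-yl group in place of the vinyl group, either configuration at the new ring carbon) | C1(OOCO1)[C@H](C)[C@@H]2CC[C@@](C)(CO)OO2 | intermediate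
24 | (2R)-2-[(3S,6S)-6-(hydroxymethyl)-6-methyl-1,2-dioxan-3-yl]propanal | O=C[C@H](C)[C@@H]1CC[C@@](C)(CO)OO1 | intermediate
25 | (2R)-2-[(3S,6S)-6-(hydroxymethyl)-6-methyl-1,2-dioxan-3-yl]propanoic acid | OC(=O)[C@H](C)[C@@H]1CC[C@@](C)(CO)OO1 | intermediate
26 | methyl (2R)-2-[(3S,6S)-6-(hydroxymethyl)-6-methyl-1,2-dioxan-3-yl]propanoate | COC(=O)[C@H](C)[C@@H]1CC[C@@](C)(CO)OO1 | intermediate
27 | methyl (2R)-2-[(3S,6S)-6-formyl-6-methyl-1,2-dioxan-3-yl]propanoate | COC(=O)[C@H](C)[C@@H]1CC[C@@](C)(C=O)OO1 | intermediate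
28 | methyl (2R)-2-[(3S,6S)-6-methyl-6-[(E)-2-(2,6,6-trimethyl-3-oxocyclohex-1-en-1-yl)ethenyl]-1,2-dioxan-3-yl]propanoate | COC(=O)[C@H](C)[C@@H]1CC[C@@](C)(/C=C/C2=C(C)C(=O)CCC2(C)C)OO1 | intermediate
29 | methyl (2R)-2-[(3S,6R)-6-methyl-6-[2-(2,6,6-trimethyl-3-oxocyclohex-1-en-1-yl)ethyl]-1,2-dioxan-3-yl]propanoate (methyl diacarnoate A) | COC(=O)[C@H](C)[C@@H]1CC[C@@](C)(CCC2=C(C)C(=O)CCC2(C)C)OO1 | target

**Step count and risks**

Total step count: 18 (ring A branch 6, ring B branch 10, union 2).
Longest linear sequence: 12 steps (steps 7 to 18, from 12).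

Steps most likely to fail:

1. Step 4. The borrowed hydrogen may not be returned cleanly: the transient aldehyde can be drained by intermolecular hemiacetal dehydrogenation (ester formation) or by hydroxide attack before the aldol closure, or the cycle can stall at the dienone stage. Fallback, setting out from 5 and coming back at 9: the three events are run as separate stoichiometric operations. DMP oxidation of 5 (through its open form) gives keto aldehyde 7, now isolated. KOH in MeOH closes the same C4′–C5′ bond by aldol condensation to dienone 8. [(Ph3P)CuH]6 in toluene then delivers hydride only to the disubstituted enone, giving 9. This detour passes only through compounds of the list (F0).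

2. Step 13. E2 elimination of the β-branched secondary mesylate toward the allylic hydrogen, or base-induced Grob-type fragmentation of the β-hydroxy hydroperoxide, may outrun the 6-exo-tet substitution. Fallback, setting out from 17 and coming back at 22: ring closure by base-free, silver-assisted halide displacement. The enantiomeric (S,S)-tartrate (Z)-crotylboronate converts 17, through the borate ester diisopropyl (4S,5S)-2-{[(3S,4S)-3-methyl-6-[(2R)-2-methyloxiran-2-yl]hex-1-en-4-yl]oxy}-1,3,2-dioxaborolane-4,5-dicarboxylate F1, into the syn alcohol (3S,4S)-3-methyl-6-[(2R)-2-methyloxiran-2-yl]hex-1-en-4-ol F2. Appel bromination (CBr4, PPh3, CH2Cl2, 0 °C) inverts the carbinol carbon to give (2R)-2-[(3R,4S)-3-bromo-4-methylhex-5-en-1-yl]-2-methyloxirane F3. Perhydrolysis as in step 12 gives (2S,5R,6S)-5-bromo-2-hydroperoxy-2,6-dimethyloct-7-en-1-ol F4. AgO2CCF3 in CH2Cl2 then abstracts bromide while the hydroperoxide closes the ring with a second inversion, giving 22.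

3. Step 12. Ionisation of the tertiary epoxide carbon ahead of peroxide delivery (erosion of configuration at C6), attack at the primary epoxide carbon, or acid-induced rearrangement of the epoxide may compete. Fallback, setting out from 20 and coming back at 22 (bypassing 21): the two C–O bond formations are run in the opposite order. The mesylate of 20 is displaced first by hydrogen peroxide (aqueous H2O2, KOH, MeOH, 0 °C; SN2 with inversion) to give the secondary hydroperoxide (2R)-2-[(3S,4S)-3-hydroperoxy-4-methylhex-5-en-1-yl]-2-methyloxirane F5, with the epoxide intact. Catalytic camphorsulfonic acid in CH2Cl2 then lets the tethered hydroperoxide open the epoxide at its tertiary carbon in a 6-exo-tet mode, the tether enforcing backside attack, to give 22.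

**Further compounds**

F0 | step 4 | none | none
F1 | step 13 | diisopropyl (4S,5S)-2-{[(3S,4S)-3-methyl-6-[(2R)-2-methyloxiran-2-yl]hex-1-en-4-yl]oxy}-1,3,2-dioxaborolane-4,5-dicarboxylate | C=C[C@H](C)[C@@H](OB2O[C@H](C(=O)OC(C)C)[C@@H](C(=O)OC(C)C)O2)CC[C@]1(C)CO1
F2 | step 13 | (3S,4S)-3-methyl-6-[(2R)-2-methyloxiran-2-yl]hex-1-en-4-ol | C=C[C@H](C)[C@@H](O)CC[C@]1(C)CO1
F3 | step 13 | (2R)-2-[(3R,4S)-3-bromo-4-methylhex-5-en-1-yl]-2-methyloxirane | C=C[C@H](C)[C@H](Br)CC[C@]1(C)CO1
F4 | step 13 | (2S,5R,6S)-5-bromo-2-hydroperoxy-2,6-dimethyloct-7-en-1-ol | C=C[C@H](C)[C@H](Br)CC[C@@](C)(CO)OO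
F5 | step 12 | (2R)-2-[(3S,4S)-3-hydroperoxy-4-methylhex-5-en-1-yl]-2-methyloxirane | C=C[C@H](C)[C@@H](OO)CC[C@]1(C)CO1
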